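**Assumption:** methylating, brominating, silylating and acylating agents, Mg and MeNHOMe·HCl are treated as reagents; (S)-propylene oxide and ethyl (S)-lactate are bought enantiopure; each reaction is counted once even where its product feeds two branches.

**Retrosynthetic overview**
- The target acetate comes from the erythro (1S,2R) alcohol, which comes from chelation-controlled reduction of an (R)-α-aryloxy ketone.
- Key late disconnection: the aryl–O–C bond of that ketone, made by an invertive Mitsunobu between a two-ring "AB" phenol (28 non-H atoms) and (S)-2-hydroxy-1-(3,4,5-trimethoxyphenyl)propan-1-one (17 non-H atoms).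
- The AB phenol comes from a second invertive Mitsunobu between (E)-4-propenyl-2,6-dimethoxyphenol and a silyl-protected (S)-1-arylpropan-2-ol (aryl Grignard + (S)-propylene oxide).
- The hydroxy ketone comes from 3,4,5-trimethoxyphenylmagnesium bromide and the Weinreb amide of ethyl (S)-lactate.
- No ring is constructed: all three benzene rings come from resorcinol via 2,6-dimethoxyphenol (ring A by allylation, para-Claisen and isomerisation; rings B and C by para-bromination).

**Route**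

Step 1
Reactants: 1 resorcinol
Product: 2 1,3-dimethoxybenzene
Conditions: Me2SO4 (2.2 equiv), aq. NaOH, ≤40 °C then reflux
Reagents that add atoms: dimethyl sulfate, COS(=O)(=O)OC
Why: Williamson O-methylation of both phenoxide oxygens by the hard electrophile dimethyl sulfate.

Step 2
Reactants: 2 1,3-dimethoxybenzene
Product: 5 2,6-dimethoxyphenol, via 2,6-dimethoxyphenyllithium 3 (not isolated), via dimethyl (2,6-dimethoxyphenyl)boronate 4 (not isolated)
Conditions: n-BuLi, THF, 0 °C → rt; B(OMe)3, −78 °C → rt; AcOH, 30% H2O2, 0 °C → rt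
Reagents that add atoms: hydrogen peroxide, OO
Why: Directed ortho-metalation occurs at C2 between the two methoxy groups, and borylation followed by oxidative 1,2-aryl migration from boron to oxygen installs the hydroxyl there.

Step 3
Reactants: 5 2,6-dimethoxyphenol; 6 allyl bromide
Product: 7 2-(allyloxy)-1,3-dimethoxybenzene
Conditions: K2CO3, acetone, reflux
Reagents that add atoms: none
Why: Williamson etherification (SN2) of the phenoxide on the unhindered allylic bromide.

Step 4
Reactants: 7 2-(allyloxy)-1,3-dimethoxybenzene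
Product: 8 4-allyl-2,6-dimethoxyphenol
Conditions: N,N-diethylaniline, 210 °C, N2
Reagents that add atoms: none
Why: Aromatic para-Claisen rearrangement, in which the [3,3] shift to a blocked ortho position is followed by a Cope [3,3] shift to C4 and tautomerisation to the phenol.

Step 5
Reactants: 8 4-allyl-2,6-dimethoxyphenol
Product: 9 2,6-dimethoxy-4-[(E)-prop-1-enyl]phenol
Conditions: RuHCl(CO)(PPh3)3 (1 mol %), toluene, 80 °C; recrystallise
Reagents that add atoms: none
Why: Ru–H catalysed alkene isomerisation (hydrometalation/β-hydride elimination) moves the double bond into conjugation and gives the thermodynamically favoured E isomer (≥95:5 before crystallisation).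

Step 6
Reactants: 5 2,6-dimethoxyphenol
Product: 10 4-bromo-2,6-dimethoxyphenol
Conditions: NBS (1.0 equiv), NaH (cat.), CHCl3, −45 °C → rt
Reagents that add atoms: N-bromosuccinimide, O=C1CCC(=O)N1Br
Why: Electrophilic aromatic bromination steered to the position para to the phenoxide oxygen by the catalytic base and low temperature.

Step 7
Reactants: 10 4-bromo-2,6-dimethoxyphenol
Product: 11 (4-bromo-2,6-dimethoxyphenoxy)(tert-butyl)dimethylsilane
Conditions: TBSCl, imidazole, DMF, rt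
Reagents that add atoms: tert-butyldimethylsilyl chloride, CC(C)(C)[Si](C)(C)Cl
Why: Imidazole-promoted O-silylation masks the phenol as a TBS ether that tolerates Grignard formation and Mitsunobu conditions.

Step 8
Reactants: 11 (4-bromo-2,6-dimethoxyphenoxy)(tert-butyl)dimethylsilane; 12 (S)-2-methyloxirane
Product: 14 (2S)-1-[4-(tert-butyldimethylsilyloxy)-3,5-dimethoxyphenyl]propan-2-ol, via [4-(tert-butyldimethylsilyloxy)-3,5-dimethoxyphenyl]magnesium bromide 13 (not isolated)
Conditions: Mg (I2 cat.), THF, reflux; CuI (10 mol %), 12 (1.3 equiv), −30 → 0 °C; aq. NH4Cl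
Reagents that add atoms: none
Why: Copper-catalysed Grignard opening of the epoxide at its unsubstituted CH2 carbon leaves the stereocentre untouched, so the (S) configuration of 12 is carried into the carbinol.

Step 9
Reactants: 14 (2S)-1-[4-(tert-butyldimethylsilyloxy)-3,5-dimethoxyphenyl]propan-2-ol; 9 2,6-dimethoxy-4-[(E)-prop-1-enyl]phenol
Product: 15 tert-butyl{2,6-dimethoxy-4-[(2R)-2-{2,6-dimethoxy-4-[(E)-prop-1-enyl]phenoxy}propyl]phenoxy}dimethylsilane
Conditions: PPh3 (1.5 equiv), DIAD (1.5 equiv), 9 (1.2 equiv), toluene (high concentration), 0 °C → rt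
Reagents that add atoms: none
Why: Mitsunobu etherification, in which SN2 attack of the phenoxide on the alkoxyphosphonium ion inverts the (S) carbinol to the (R) aryl ether.

Step 10
Reactants: 15 tert-butyl{2,6-dimethoxy-4-[(2R)-2-{2,6-dimethoxy-4-[(E)-prop-1-enyl]phenoxy}propyl]phenoxy}dimethylsilane
Product: 16 2,6-dimethoxy-4-[(2R)-2-{2,6-dimethoxy-4-[(E)-prop-1-enyl]phenoxy}propyl]phenol
Conditions: TBAF (1.1 equiv), AcOH (1.1 equiv), THF, 0 °C
Reagents that add atoms: none
Why: Fluoride-driven desilylation frees the phenol under buffered conditions that leave the propenyl group and the alkyl aryl ether intact.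

Step 11
Reactants: 10 4-bromo-2,6-dimethoxyphenol
Product: 17 5-bromo-1,2,3-trimethoxybenzene
Conditions: MeI, K2CO3, DMF, rt
Reagents that add atoms: iodomethane, CI
Why: Williamson O-methylation of the phenoxide completes the 3,4,5-trimethoxyaryl pattern.

Step 12
Reactants: 18 ethyl (S)-lactate
Product: 19 (2S)-2-hydroxy-N-methoxy-N-methylpropanamide
Conditions: MeNHOMe·HCl (2.5 equiv), i-PrMgCl (5 equiv), THF, −20 → 0 °C
Reagents that add atoms: N,O-dimethylhydroxylamine hydrochloride, CNOC.Cl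
Why: Aminolysis of the ester by the magnesium amide gives the Weinreb amide, with the stereocentre protected from enolisation as its magnesium alkoxide.

Step 13
Reactants: 17 5-bromo-1,2,3-trimethoxybenzene; 19 (2S)-2-hydroxy-N-methoxy-N-methylpropanamide
Product: 21 (2S)-2-hydroxy-1-(3,4,5-trimethoxyphenyl)propan-1-one, via (3,4,5-trimethoxyphenyl)magnesium bromide 20 (not isolated)
Conditions: 17, Mg, THF, reflux; 19 pre-treated with i-PrMgCl (1.0 equiv), THF, −20 °C; then the Grignard (1.4 equiv), 0 °C → rt; aq. NH4Cl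
Reagents that add atoms: none
Why: Weinreb ketone synthesis, in which the stable chelated tetrahedral intermediate stops over-addition and the (S) centre is not touched.

Step 14
Reactants: 16 2,6-dimethoxy-4-[(2R)-2-{2,6-dimethoxy-4-[(E)-prop-1-enyl]phenoxy}propyl]phenol; 21 (2S)-2-hydroxy-1-(3,4,5-trimethoxyphenyl)propan-1-one
Product: 22 (2R)-2-{2,6-dimethoxy-4-[(2R)-2-{2,6-dimethoxy-4-[(E)-prop-1-enyl]phenoxy}propyl]phenoxy}-1-(3,4,5-trimethoxyphenyl)propan-1-one
Conditions: PPh3 (1.5 equiv), DIAD (1.5 equiv, slow addition), 21 (1.2 equiv), toluene, 0 °C → rt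
Reagents that add atoms: none
Why: Mitsunobu etherification joins the two large fragments, the carbonyl-activated alkoxyphosphonium being displaced by the phenoxide with clean SN2 inversion from (S) to (R).

Step 15
Reactants: 22 (2R)-2-{2,6-dimethoxy-4-[(2R)-2-{2,6-dimethoxy-4-[(E)-prop-1-enyl]phenoxy}propyl]phenoxy}-1-(3,4,5-trimethoxyphenyl)propan-1-one
Product: 23 (1S,2R)-2-{2,6-dimethoxy-4-[(2R)-2-{2,6-dimethoxy-4-[(E)-prop-1-enyl]phenoxy}propyl]phenoxy}-1-(3,4,5-trimethoxyphenyl)propan-1-ol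
Conditions: Zn(BH4)2 (pre-formed Et2O solution), Et2O/THF, −20 → 0 °C; aq. NH4Cl
Reagents that add atoms: none
Why: Chelation-controlled (Cram chelate) hydride reduction, in which zinc bridges the carbonyl and aryloxy oxygens and hydride enters from the face bearing the small H on C2, gives the erythro (1S,2R) alcohol.

Step 16
Reactants: 23 (1S,2R)-2-{2,6-dimethoxy-4-[(2R)-2-{2,6-dimethoxy-4-[(E)-prop-1-enyl]phenoxy}propyl]phenoxy}-1-(3,4,5-trimethoxyphenyl)propan-1-ol
Product: 24 (1S,2R)-2-{2,6-dimethoxy-4-[(2R)-2-{2,6-dimethoxy-4-[(E)-prop-1-enyl]phenoxy}propyl]phenoxy}-1-(3,4,5-trimethoxyphenyl)propyl acetate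
Conditions: Ac2O, pyridine, DMAP (cat.), CH2Cl2, rt
Reagents that add atoms: acetic anhydride, CC(=O)OC(C)=O
Why: DMAP-catalysed O-acylation of the secondary benzylic alcohol proceeds with retention because no bond to the stereocentre is broken.

**Compound list**

1 | resorcinol | Oc1cccc(O)c1 | starting material
2 | 1,3-dimethoxybenzene | COc1cccc(OC)c1 | intermediate
3 | 2,6-dimethoxyphenyllithium | [Li]c1c(OC)cccc1OC | intermediate
4 | dimethyl (2,6-dimethoxyphenyl)boronate | COB(OC)c1c(OC)cccc1OC | intermediate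
5 | 2,6-dimethoxyphenol | COc1cccc(OC)c1O | intermediate
6 | allyl bromide | C=CCBr | starting material
7 | 2-(allyloxy)-1,3-dimethoxybenzene | C=CCOc1c(OC)cccc1OC | intermediate
8 | 4-allyl-2,6-dimethoxyphenol | C=CCc1cc(OC)c(O)c(OC)c1 | intermediate
9 | 2,6-dimethoxy-4-[(E)-prop-1-enyl]phenol | C/C=C/c1cc(OC)c(O)c(OC)c1 | intermediate
10 | 4-bromo-2,6-dimethoxyphenol | COc1cc(Br)cc(OC)c1O | intermediate
11 | (4-bromo-2,6-dimethoxyphenoxy)(tert-butyl)dimethylsilane | COc1cc(Br)cc(OC)c1O[Si](C)(C)C(C)(C)C | intermediate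
12 | (S)-2-methyloxirane | C[C@H]1CO1 | starting material
13 | [4-(tert-butyldimethylsilyloxy)-3,5-dimethoxyphenyl]magnesium bromide | COc1cc([Mg]Br)cc(OC)c1O[Si](C)(C)C(C)(C)C | intermediate
14 | (2S)-1-[4-(tert-butyldimethylsilyloxy)-3,5-dimethoxyphenyl]propan-2-ol | C[C@H](O)Cc1cc(OC)c(O[Si](C)(C)C(C)(C)C)c(OC)c1 | intermediate
15 | tert-butyl{2,6-dimethoxy-4-[(2R)-2-{2,6-dimethoxy-4-[(E)-prop-1-enyl]phenoxy}propyl]phenoxy}dimethylsilane | C/C=C/c1cc(OC)c(O[C@H](C)Cc2cc(OC)c(O[Si](C)(C)C(C)(C)C)c(OC)c2)c(OC)c1 | intermediate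
16 | 2,6-dimethoxy-4-[(2R)-2-{2,6-dimethoxy-4-[(E)-prop-1-enyl]phenoxy}propyl]phenol | C/C=C/c1cc(OC)c(O[C@H](C)Cc2cc(OC)c(O)c(OC)c2)c(OC)c1 | intermediate
17 | 5-bromo-1,2,3-trimethoxybenzene | COc1cc(Br)cc(OC)c1OC | intermediate
18 | ethyl (S)-lactate | CCOC(=O)[C@H](C)O | starting material
19 | (2S)-2-hydroxy-N-methoxy-N-methylpropanamide | CON(C)C(=O)[C@H](C)O | intermediate
20 | (3,4,5-trimethoxyphenyl)magnesium bromide | COc1cc([Mg]Br)cc(OC)c1OC | intermediate
21 | (2S)-2-hydroxy-1-(3,4,5-trimethoxyphenyl)propan-1-one | COc1cc(cc(OC)c1OC)C(=O)[C@H](C)O | intermediate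
22 | (2R)-2-{2,6-dimethoxy-4-[(2R)-2-{2,6-dimethoxy-4-[(E)-prop-1-enyl]phenoxy}propyl]phenoxy}-1-(3,4,5-trimethoxyphenyl)propan-1-one | C/C=C/c1cc(OC)c(O[C@H](C)Cc2cc(OC)c(O[C@H](C)C(=O)c3cc(OC)c(OC)c(OC)c3)c(OC)c2)c(OC)c1 | intermediate
23 | (1S,2R)-2-{2,6-dimethoxy-4-[(2R)-2-{2,6-dimethoxy-4-[(E)-prop-1-enyl]phenoxy}propyl]phenoxy}-1-(3,4,5-trimethoxyphenyl)propan-1-ol | C/C=C/c1cc(OC)c(O[C@H](C)Cc2cc(OC)c(O[C@H](C)[C@@H](O)c3cc(OC)c(OC)c(OC)c3)c(OC)c2)c(OC)c1 | intermediate
24 | (1S,2R)-2-{2,6-dimethoxy-4-[(2R)-2-{2,6-dimethoxy-4-[(E)-prop-1-enyl]phenoxy}propyl]phenoxy}-1-(3,4,5-trimethoxyphenyl)propyl acetate | C/C=C/c1cc(OC)c(O[C@H](C)Cc2cc(OC)c(O[C@H](C)[C@@H](OC(C)=O)c3cc(OC)c(OC)c(OC)c3)c(OC)c2)c(OC)c1 | target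

**Step count**

Total step count: 16.
Longest linear sequence: 10 steps (1, 2, 6, 7, 8, 9, 10, 14, 15, 16; the path through steps 3–5 is equally long), which is 10/16 of the total.

**Steps most likely to fail, with fallbacks**

Step 14 (Mitsunobu of the hindered phenol 16 with hydroxy ketone 21). The risks are low conversion with the di-ortho-substituted phenol and partial epimerisation of the α-aryloxy ketone. The fallback sets out from 16 and forms the C–C bond to ring C instead of the C–O bond. A Mitsunobu reaction of 16 with ethyl (S)-lactate 18 (PPh3, DIAD, THF; inversion) gives ethyl (2R)-2-{2,6-dimethoxy-4-[(2R)-2-{2,6-dimethoxy-4-[(E)-prop-1-enyl]phenoxy}propyl]phenoxy}propanoate F4. Treatment with MeNHOMe·HCl and i-PrMgCl in THF at −20 °C converts it into (2R)-2-{2,6-dimethoxy-4-[(2R)-2-{2,6-dimethoxy-4-[(E)-prop-1-enyl]phenoxy}propyl]phenoxy}-N-methoxy-N-methylpropanamide F5. Addition of Grignard reagent 20 at 0 °C then comes back to the route at 22.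

Step 9 (Mitsunobu of phenol 9 with the unactivated secondary alcohol 14). The risks are E2 elimination to the conjugated propenylarene and slow substitution. The fallback sets out from 9 and takes the stereocentre from lactate instead of propylene oxide. A Mitsunobu reaction of 9 with ethyl (S)-lactate 18 (inversion) gives ethyl (2R)-2-{2,6-dimethoxy-4-[(E)-prop-1-enyl]phenoxy}propanoate F1. LiAlH4 in THF at 0 °C reduces it to (2R)-2-{2,6-dimethoxy-4-[(E)-prop-1-enyl]phenoxy}propan-1-ol F2, and TsCl in pyridine gives (2R)-2-{2,6-dimethoxy-4-[(E)-prop-1-enyl]phenoxy}propyl 4-methylbenzenesulfonate F3. Li2CuCl4-catalysed sp3–sp2 coupling of F3 with Grignard reagent 13 (made from 11 as in step 8) in THF at −20 °C → rt forms the ArCH2–C bond and comes back to the route at 15.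

Step 15 (erythro-selective reduction). The risk is a poor erythro:threo ratio if chelation by the hindered aryloxy oxygen is weak. The fallback sets out from 22 and sets C1 by invertive esterification. K-Selectride in THF at −78 °C (non-chelating, Felkin–Anh) gives the threo alcohol (1R,2R)-2-{2,6-dimethoxy-4-[(2R)-2-{2,6-dimethoxy-4-[(E)-prop-1-enyl]phenoxy}propyl]phenoxy}-1-(3,4,5-trimethoxyphenyl)propan-1-ol F6; any threo material separated after step 15 can be used as well. A Mitsunobu reaction with 4-nitrobenzoic acid (PPh3, DIAD, THF) inverts C1 to give (1S,2R)-2-{2,6-dimethoxy-4-[(2R)-2-{2,6-dimethoxy-4-[(E)-prop-1-enyl]phenoxy}propyl]phenoxy}-1-(3,4,5-trimethoxyphenyl)propyl 4-nitrobenzoate F7. Methanolysis with K2CO3 in MeOH comes back to the route at 23.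

**Further compounds**

F1 | step 9 | ethyl (2R)-2-{2,6-dimethoxy-4-[(E)-prop-1-enyl]phenoxy}propanoate | C/C=C/c1cc(OC)c(O[C@H](C)C(=O)OCC)c(OC)c1
F2 | step 9 | (2R)-2-{2,6-dimethoxy-4-[(E)-prop-1-enyl]phenoxy}propan-1-ol | C/C=C/c1cc(OC)c(O[C@H](C)CO)c(OC)c1
F3 | step 9 | (2R)-2-{2,6-dimethoxy-4-[(E)-prop-1-enyl]phenoxy}propyl 4-methylbenzenesulfonate | C/C=C/c1cc(OC)c(O[C@H](C)COS(=O)(=O)c2ccc(C)cc2)c(OC)c1
F4 | step 14 | ethyl (2R)-2-{2,6-dimethoxy-4-[(2R)-2-{2,6-dimethoxy-4-[(E)-prop-1-enyl]phenoxy}propyl]phenoxy}propanoate | C/C=C/c1cc(OC)c(O[C@H](C)Cc2cc(OC)c(O[C@H](C)C(=O)OCC)c(OC)c2)c(OC)c1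
F5 | step 14 | (2R)-2-{2,6-dimethoxy-4-[(2R)-2-{2,6-dimethoxy-4-[(E)-prop-1-enyl]phenoxy}propyl]phenoxy}-N-methoxy-N-methylpropanamide | C/C=C/c1cc(OC)c(O[C@H](C)Cc2cc(OC)c(O[C@H](C)C(=O)N(C)OC)c(OC)c2)c(OC)c1
F6 | step 15 | (1R,2R)-2-{2,6-dimethoxy-4-[(2R)-2-{2,6-dimethoxy-4-[(E)-prop-1-enyl]phenoxy}propyl]phenoxy}-1-(3,4,5-trimethoxyphenyl)propan-1-ol | C/C=C/c1cc(OC)c(O[C@H](C)Cc2cc(OC)c(O[C@H](C)[C@H](O)c3cc(OC)c(OC)c(OC)c3)c(OC)c2)c(OC)c1
F7 | step 15 | (1S,2R)-2-{2,6-dimethoxy-4-[(2R)-2-{2,6-dimethoxy-4-[(E)-prop-1-enyl]phenoxy}propyl]phenoxy}-1-(3,4,5-trimethoxyphenyl)propyl 4-nitrobenzoate | C/C=C/c1cc(OC)c(O[C@H](C)Cc2cc(OC)c(O[C@H](C)[C@@H](OC(=O)c4ccc(cc4)[N+](=O)[O-])c3cc(OC)c(OC)c(OC)c3)c(OC)c2)c(OC)c1
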